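common to all: substrate 0.050 M
- south-west: reagent 0.073 M; run made earlier
- south-east: reagent 0.078 M; run made earlier
- south: reagent 0.097 M; run made earlier
- birch: reagent 0.0600 M; time 3.0 d
- oak: reagent 0.125 M; time 3.0 d

| run | time / h | tris adduct / % | single product / % | substrate / % |
|---|---|---|---|---|
| south-west | 3.00 | 4 | 26 | 69 |
| south-west | 10.0 | 2 | 57 | 38 |
| south-west | 15.0 | 5 | 60 | 25 |
| south-west | 25.0 | 11 | 62 | 23 |
| south-west | 40.0 | 15 | 63 | 10 |
| south-east | 3.00 | 0 | 33 | 71 |
| south-east | 10.0 | 3 | 57 | 36 |
| south-east | 15.0 | 8 | 61 | 23 |
| south-east | 25.0 | 11 | 64 | 16 |
| south-east | 40.0 | 16 | 66 | 11 |
| south | 8.00 | 0 | 57 | 35 |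
| south | 15.0 | 10 | 62 | 19 |
| south | 20.0 | 14 | 68 | 13 |
| south | 30.0 | 20 | 68 | 6 |
| south | 40.0 | 26 | 59 | 4 |

(standard deviation of a reading: 2 percentage points)

- which of these holds the largest part of the substrate at the end of birch (single product / bis adduct / substrate / tris adduct)
- which of these holds the largest part of the substrate at the end of oak (single product / bis adduct / substrate / tris adduct)
- tris adduct at the end of oak, in percent of the substrate charged

- what was read earlier has a scatter of 2 percentage points, one standard deviation

Minutes. Early times came first: the kineticist noted that in the south run substrate was down to 35% at 8.00 h while tris adduct read 0%, and she argued that the step to count is the one out of single product. She read it from the same run. The share past single product, meaning neither substrate nor single product, rose from 19.0% at 15.0 h to 37.0% at 40.0 h. At 30.0 h single product read 68%, and with one reagent used per single product, two per bis adduct and three per tris adduct, c(reagent) came to 0.0270 M. Her reading of the rate constant of that step, with the scatter of the readings in it, was k = 0.392 /M/h.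

My own reckoning followed. Oak needs 0.150 M of reagent to take all substrate to tris adduct, more than its 0.125 M, so as a rough estimate I halved the 0.0750 M left once substrate has become single product and held c(reagent) at 0.0375 M. That gives single product a pseudo-first-order half-life of 47.1 h, and oak holds 1.53 of them: the half-life count, time divided by that half-life. So my estimate for single product at the end of oak is 34.7%. Taking the 11.0% missing from the last south reading as bis adduct leaves tris adduct at 54.3%. Birch's count, reckoned the same way, is 0.204, so I put single product first there.

The forecast named single product for birch and tris adduct for oak, with 50% (42% to 58%), below my figure: “Tris leads, narrowly.”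

The flask gives single product for birch and tris adduct for oak, at 51.5%, with single product at 36.6% against the 34.7% from the count.

    reagent + bis adduct ⇌ tris adduct + released group (K = 1.50, k = 3.77 /M/h)
    crystals ⇌ released group, rate k2*(cs2 - [released group]) while solid is left; crystals form when [released group] > cs2 (solubility = 4.60 mM, k = 20.8 /h)
    substrate + reagent → single product + released group (k = 1.88 /M/h)
    reagent + single product → bis adduct + released group (k = 0.414 /M/h)

A neighbouring flask keeps oak's reagent but holds 0.013 M of substrate, which puts reagent at 9.62 equiv. Its full demand of 0.0390 M is less than the charge, so the count holds c(reagent) at 0.0990 M, the mean of 0.112 M after the first step and 0.0860 M after the full demand. The count becomes 4.03, which gives an estimate of 6.12% for single product. That flask holds 7.08% single product and 89.0% tris adduct.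

Readings and results were computed for substances that don't exist; scatter was added.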